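- The pitfall is to rank these flasks by how gently the charge goes in, when the share of target in target plus over-reaction product (the selectivity) may only show how little has happened yet.

| setting | maple | larch | alder | elm | south-west | north-east | south | north-west |
|---|---|---|---|---|---|---|---|---|
| starting material | 0.10 M | 0.10 M | 0.10 M | 0.15 M | 0.10 M | 0.10 M (fed, over 12 min) | 0.10 M (fed, over 12 min) | 0.10 M |
| coupling partner | 0.060 M | 0.084 M | 0.13 M | 0.060 M | 0.0600 M (fed, over 12 min) | 0.0600 M | 0.0600 M | 0.0600 M |
| free catalyst | 7.5 mM | 7.5 mM | 7.5 mM | 7.5 mM | 7.5 mM | 7.5 mM | 7.5 mM | 7.5 mM |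
| temperature | −10 °C | 5 °C | −10 °C | 5 °C | 5 °C |  | 5 °C | 5 °C |
| remark | run made earlier | run made earlier | run made earlier | run made earlier | all else is in the flask from the start; the feed brings no volume worth counting | the addition at −35 °C, then warmed to 5 °C; the feed brings no volume worth counting | all else is in the flask from the start; the feed brings no volume worth counting | everything together at the start |
| time |  |  |  |  | 15 min | 15 min | 15 min | 15 min |

| run | time / min | target / % | over-reaction product / % |
|---|---|---|---|
| maple | 3.00 | 1.9 | 0 |
| maple | 8.00 | 3.6 | 0 |
| maple | 15.0 | 8.1 | 3.2 |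
| maple | 20.0 | 11.3 | 3.3 |
| maple | 30.0 | 13.9 | 3.7 |
| larch | 4.00 | 6.4 | 0 |
| larch | 8.00 | 13.8 | 4.7 |
| larch | 10.0 | 15.7 | 4.4 |
| larch | 15.0 | 18.3 | 8.7 |
| larch | 20.0 | 21.1 | 12.1 |
| alder | 3.00 | 2.5 | 0 |
| alder | 5.00 | 3.0 | 1.0 |
| alder | 10.0 | 8.1 | 0.9 |
| alder | 20.0 | 17.0 | 3.3 |
| alder | 40.0 | 26.4 | 7.4 |
| elm | 1.50 | 2.9 | 1.4 |
| elm | 5.00 | 6.0 | 0 |
| elm | 8.00 | 10.1 | 3.3 |
| elm | 12.0 | 11.2 | 3.1 |
| elm | 20.0 | 14.9 | 7.6 |

(readings scatter by 1 percentage point)

- the flask with the highest share of target in target plus over-reaction product ("all alike" if they lie within 1.5 percentage points) (south-west / north-east / south / north-west / all alike)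
- share of target in target plus over-reaction product at the end, south-west
- share of target in target plus over-reaction product at the end, north-east
- share of target in target plus over-reaction product at the end, south
- share of target in target plus over-reaction product at the end, north-west



- I compare two rates at one moment. I take the rate of over-reaction to go with c(target) and the rate of forming as steady at low turnover, so their ratio drifts up with Z, the turnover: target plus over-reaction product as a fraction of the starting material charged.
- Summed over the run, c(over-reaction product) then grows as Z squared and the lost share as a constant times Z. The larch reading at 20.0 min gives 1.10 for that constant, the over-reaction index g, over-reaction product divided by Z squared; it is a reading and carries the scatter of 1 percentage point.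
- Now I turn the question round. On one g for all flasks, they count as alike if their Z values lie within 1.4 points, and north-east loses its lead if its Z passes another flask's.
- I leave the cold addition in north-east out of the count. Its warm stretch of 3.00 min at the early larch pace gives an estimated Z of 4.80%. For north-west I take the larch Z at 15.0 min, 27.0%, although larch holds more coupling partner. South-west and south stay warm longer than north-east, so I expect more Z there.
- That gap of 22 points is far wider than the width needed, so I commit to north-east, with a share near 94.7% against 70.4% in north-west.
- The forecast also names north-east, but with lower shares than mine: 88% there and 66% in north-west, with 69% in south-west and 73% in south. Its ground for north-east is “almost nothing happens at −35 °C (about 11× slower), leaving only about 3 min warm”.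

- The flasks end at 77.0% in south-west, 93.2% in north-east, 77.5% in south and 69.7% in north-west, so north-east leads, and the forecast lies 5.2 points below it there.

    free catalyst + target → free catalyst + over-reaction product (k = 0.130 M⁻¹ s⁻¹, Ea = 52.0 kJ mol⁻¹)
    starting material + free catalyst ⇌ catalyst intermediate A (K = 5.90 M⁻¹, k = 0.110 M⁻¹ s⁻¹, Ea = 40.0 kJ mol⁻¹, ΔH = −9.00 kJ mol⁻¹)
    coupling partner + by-product ⇌ idle adduct, settled at all times (K = 59.0 M⁻¹, ΔH = −19.0 kJ mol⁻¹)
    catalyst intermediate B → by-product + catalyst intermediate C (k = 0.640 s⁻¹, Ea = 61.0 kJ mol⁻¹)
    catalyst intermediate C ⇌ free catalyst + target (K = 8.70 M, k = 0.410 s⁻¹, Ea = 68.0 kJ mol⁻¹, ΔH = −50.0 kJ mol⁻¹)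
    coupling partner + catalyst intermediate A ⇌ catalyst intermediate B (K = 10.0 M⁻¹, k = 0.510 M⁻¹ s⁻¹, Ea = 52.0 kJ mol⁻¹, ΔH = −45.0 kJ mol⁻¹)
    (constants at 5 °C)

- In north-east, the turning of catalyst intermediate B into by-product and catalyst intermediate C has done half of its turnover up to 15 min by 13.4 min, later than the end of the feed at 12 min. North-east stands at Z of 6.38%, and g times Z gives a lost share of 7.00% against the 6.80% found. The neighbour of north-east with 0.0030 M of free catalyst reaches Z of 2.70%, g then gives a share of 97.0%, and that flask shows 97.3%.

The earlier runs and the new flask were computed for substances that don't exist, and the scatter is random.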